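**Plan**

- Cuts (labdane numbering): C12–C13 (alkylzinc + (Z)-iodoenoate), C8=C17 (ketone methylenation) and C9–C11 (C9 enolate + bromoacetate). C9–C20 is then re-formed on paper, and the resulting cyclopropyl ketone is cut at C9–C10 and C9–C20 to a monocyclic diazoketone. Ring A is cut at C5–C6 (allylation) and C10–C20 (silylmethyl addition).
- Enabling feature: C9 is bonded to the quaternary C10 that bears the angular methyl C20 and is α to C8, so a C9–C10–C20 cyclopropane beside a C8 ketone stores both the methyl and a regiodefined C9 enolate.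
- Forward: ring A comes from dimedone. Ring B and the three-membered ring close together when the C9 keto-carbenoid adds to the exocyclic C10=C20 alkene. Li/NH3 opens C9–C20, the enolate takes C11–C12, and C13–C16 is joined last by Negishi coupling.
- Stereochemistry: C5 from Pd-catalysed asymmetric allylation; C2 from oxazaborolidine-controlled reduction; C10 from equatorial-face cyclopropanation directed by the axial C4 methyl; C9 by equilibration to the equatorial side chain; C13=C14 from anti-hydroiodination and stereoretentive coupling.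

Key step: step 11

Assumption: the usual sense of induction is taken for both chiral reagents (the (S,S)-ligand of step 3 giving (R)-6; the (S)-oxazaborolidine of step 5 treating the alkenyl side as the large group); where it proves opposite, the enantiomeric reagent is used and nothing else changes.

**Route**

Step 1
Reactants: 1 dimedone
Product: 2 3-isobutoxy-5,5-dimethylcyclohex-2-en-1-one
Conditions: i-BuOH, p-TsOH·H2O (cat.), toluene, reflux, Dean–Stark
Reagents that add atoms: 2-methylpropan-1-ol, CC(C)CO
Why: Acid-catalysed enol etherification of the symmetric 1,3-diketone with azeotropic removal of water gives the vinylogous ester as a single constitutional isomer.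

Step 2
Reactants: 2 3-isobutoxy-5,5-dimethylcyclohex-2-en-1-one; 3 allyl chloroformate
Product: 5 allyl 5-isobutoxy-3,3-dimethylcyclohexa-1,5-dien-1-yl carbonate, via lithium dienolate 4 (not isolated)
Conditions: LiN(iPr)2 (LDA), THF, −78 °C; TMEDA; then 3, −78 → 0 °C
Reagents that add atoms: none
Why: Kinetic α′-deprotonation of the vinylogous ester gives the cross-conjugated enolate, whose hindered carbon terminus (next to the gem-dimethyl carbon) leaves O-acylation by the chloroformate as the expected course (enol carbonate formation).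

Step 3
Reactants: 5 allyl 5-isobutoxy-3,3-dimethylcyclohexa-1,5-dien-1-yl carbonate
Product: 6 (R)-6-allyl-3-isobutoxy-5,5-dimethylcyclohex-2-en-1-one
Conditions: Pd2(dba)3·CHCl3 (2.5 mol %), (S,S)-ANDEN-phenyl diphosphine ligand (5.5 mol %), 1,4-dioxane, 23 °C
Reagents that add atoms: none
Why: Pd-catalysed decarboxylative asymmetric allylic alkylation (Tsuji–Trost type): zerovalent palladium ionises the allyl carbonate, CO2 is lost, and the enolate/π-allyl ion pair recombines inside the chiral ligand pocket under neutral conditions, setting the tertiary C5 stereocentre without a base that could racemise it.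

Step 4
Reactants: 6 (R)-6-allyl-3-isobutoxy-5,5-dimethylcyclohex-2-en-1-one
Product: 8 (R)-4-allyl-5,5-dimethyl-3-[(trimethylsilyl)methyl]cyclohex-2-en-1-one, via lithium carbinolate 7 (not isolated)
Conditions: Me3SiCH2Li, THF, −78 → 0 °C; then 1 M HCl, THF, 0 °C, short contact
Reagents that add atoms: (trimethylsilyl)methyllithium, [Li]C[Si](C)(C)C; water, O
Why: Stork–Danheiser carbonyl transposition: the weakly basic α-silyl organolithium adds 1,2 to the vinylogous ester carbonyl, and mild acid hydrolysis of the enol ether with loss of the carbinol oxygen gives the transposed enone that carries C20 as CH2SiMe3; hydration of the oxocarbenium ion is expected to outrun Peterson elimination, and the C5 centre is not involved.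

Step 5
Reactants: 8 (R)-4-allyl-5,5-dimethyl-3-[(trimethylsilyl)methyl]cyclohex-2-en-1-one
Product: 9 (1R,4R)-4-allyl-5,5-dimethyl-3-[(trimethylsilyl)methyl]cyclohex-2-en-1-ol
Conditions: (S)-2-methyl-CBS-oxazaborolidine (0.3 equiv), catecholborane, toluene, −78 °C; MeOH, then aq. NaOH wash
Reagents that add atoms: none
Why: Corey–Bakshi–Shibata reduction: catecholborane delivers hydride 1,2 within the ketone–oxazaborolidine complex without touching the allyl group, so the carbinol centre (C2) is set R under reagent control, trans to the C5 allyl group; material of the wrong C5 configuration or from the wrong face ends as the cis diastereomer, which chromatography removes.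

Step 6
Reactants: 9 (1R,4R)-4-allyl-5,5-dimethyl-3-[(trimethylsilyl)methyl]cyclohex-2-en-1-ol
Product: 10 tert-butyl{[(1R,4R)-4-allyl-5,5-dimethyl-3-[(trimethylsilyl)methyl]cyclohex-2-en-1-yl]oxy}dimethylsilane
Conditions: TBSCl, imidazole, DMF, 23 °C
Reagents that add atoms: tert-butyldimethylsilyl chloride, CC(C)(C)[Si](C)(C)Cl
Why: Standard silylation of a secondary alcohol under basic conditions, which avoids acid-induced 1,4-elimination of the δ-silyl allylic alcohol.

Step 7
Reactants: 10 tert-butyl{[(1R,4R)-4-allyl-5,5-dimethyl-3-[(trimethylsilyl)methyl]cyclohex-2-en-1-yl]oxy}dimethylsilane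
Product: 11 tert-butyl{[(1R,4R)-4-allyl-3,3-dimethyl-5-methylidenecyclohexyl]oxy}dimethylsilane
Conditions: CF3CO2H (3 equiv), CH2Cl2, −20 → 0 °C, short contact; aq. NaHCO3
Reagents that add atoms: none
Why: Protodesilylation of an allylsilane with allylic shift (SE2′): the proton adds to C1, the β-silyl cation at C10 loses Me3Si, and the double bond ends exocyclic as C10=C20; the terminal alkene is inert and the silyl ether is a poor leaving group under these conditions.

Step 8
Reactants: 11 tert-butyl{[(1R,4R)-4-allyl-3,3-dimethyl-5-methylidenecyclohexyl]oxy}dimethylsilane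
Product: 13 3-[(1R,4R)-4-(tert-butyldimethylsilyloxy)-2,2-dimethyl-6-methylidenecyclohexyl]propan-1-ol, via alkylborane 12 (not isolated)
Conditions: Sia2BH (from BH3·THF and 2-methylbut-2-ene), THF, 0 °C; then NaOH, H2O2, 0 → 23 °C
Reagents that add atoms: hydrogen peroxide, OO
Why: Hydroboration–oxidation with a hindered dialkylborane: disiamylborane adds anti-Markovnikov to the monosubstituted allyl alkene much faster than to the 1,1-disubstituted, α-branched ring methylene, and alkaline peroxide turns the C–B bond into the primary alcohol.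

Step 9
Reactants: 13 3-[(1R,4R)-4-(tert-butyldimethylsilyloxy)-2,2-dimethyl-6-methylidenecyclohexyl]propan-1-ol
Product: 15 3-[(1R,4R)-4-(tert-butyldimethylsilyloxy)-2,2-dimethyl-6-methylidenecyclohexyl]propanoic acid, via aldehyde 14 (not isolated)
Conditions: TEMPO (0.2 equiv), PhI(OAc)2 (2.5 equiv), MeCN/H2O 1:1, 23 °C
Reagents that add atoms: water, O
Why: Nitroxyl-catalysed oxidation takes the primary alcohol through the aldehyde hydrate to the carboxylic acid under near-neutral, chlorine-free conditions that leave the exocyclic alkene and the silyl ether alone.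

Step 10
Reactants: 15 3-[(1R,4R)-4-(tert-butyldimethylsilyloxy)-2,2-dimethyl-6-methylidenecyclohexyl]propanoic acid
Product: 17 1-diazo-4-[(1R,4R)-4-(tert-butyldimethylsilyloxy)-2,2-dimethyl-6-methylidenecyclohexyl]butan-2-one, via mixed anhydride 16 (not isolated)
Conditions: i-BuOCOCl, Et3N, THF, −15 °C; then CH2N2 (Et2O solution, excess), 0 → 23 °C
Reagents that add atoms: diazomethane, C=[N+]=[N-]
Why: Acylation of diazomethane by a mixed carbonic anhydride (Arndt–Eistert-type diazoketone synthesis) gives the α-diazoketone without HCl, which would endanger the exocyclic alkene and the silyl ether.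

Step 11
Reactants: 17 1-diazo-4-[(1R,4R)-4-(tert-butyldimethylsilyloxy)-2,2-dimethyl-6-methylidenecyclohexyl]butan-2-one
Product: 18 (2R,5R,9S,10R)-2-(tert-butyldimethylsilyloxy)-9,20-cyclo-11,12,13,14,15,16,17-heptanorlabdan-8-one
Conditions: Cu(acac)2 (5 mol %, divalent copper), benzene, reflux, slow addition of 17 at high dilution
Reagents that add atoms: none
Why: Cu(acac)2 is reduced in situ to the active monovalent copper species, which decomposes the diazoketone with loss of N2 to an electrophilic keto-carbenoid at C9 that adds in one asynchronous step across the 1,1-disubstituted C10=C20 alkene, the closest known reaction type being the copper-catalysed intramolecular cyclopropanation of δ,ε-unsaturated diazomethyl ketones to bicyclo[4.1.0]heptan-2-ones. Ring B closes six-membered through the C9–C10 bond (tether C5–C6–C7–C8, alkene exocyclic to ring A) and the three-membered ring closes through C9–C20 in the same event. C10 is controlled by ring A, whose chair is anchored by the equatorial silyloxy group at C2 and the equatorial side chain at C5: the axial C4 methyl is 1,3-diaxial to the axial face of C10, so the carbenoid enters on the equatorial face, C9 becomes the equatorial substituent and C20 is pushed axial, which is the trans ring fusion (C20 anti to H5). C9 follows from C10 because the cyclopropane can only be cis-fused to ring B, and it is levelled to an enolate in the next step. The step needs cyclopropanation to win over insertion into the tertiary allylic C5–H bond and over carbene dimerisation; copper carbenoids prefer π-bonds to C–H bonds, and slow addition at high dilution suppresses dimerisation. An external methylene donor acting on a ring B enone would have to approach the blocked axial face, which is why the methyl carbon is supplied by the alkene and not by a reagent.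

Step 12
Reactants: 18 (2R,5R,9S,10R)-2-(tert-butyldimethylsilyloxy)-9,20-cyclo-11,12,13,14,15,16,17-heptanorlabdan-8-one; 19 tert-butyl bromoacetate
Product: 22 tert-butyl (2R,5R,9S,10R)-2-(tert-butyldimethylsilyloxy)-8-oxo-13,14,15,16,17-pentanorlabdan-12-oate, via lithium enolate 20 (not isolated), via C9-epimeric keto ester 21 (not isolated)
Conditions: Li (2.1 equiv), t-BuOH (1.0 equiv), NH3(l)/THF, −78 °C; NH3 evaporated; 19 (3 equiv), THF/DMPU, −78 → 0 °C; then NaOMe, MeOH, 23 °C
Reagents that add atoms: none
Why: Dissolving-metal cleavage of a conjugated cyclopropyl ketone followed by Stork reductive alkylation: electron transfer to the C8 carbonyl breaks the exocyclic C9–C20 bond that overlaps with the carbonyl π-system (C20 becomes the C10 methyl), the regiodefined C8–C9 lithium enolate is alkylated at C9, expectedly anti to the axial C20 methyl, and methoxide equilibration through the enolate moves the side chain to the preferred equatorial position (9S here only because the C8 carbonyl outranks C10; the spatial arrangement is that of the target).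

Step 13
Reactants: 22 tert-butyl (2R,5R,9S,10R)-2-(tert-butyldimethylsilyloxy)-8-oxo-13,14,15,16,17-pentanorlabdan-12-oate
Product: 23 tert-butyl (2R,5R,9R,10R)-2-(tert-butyldimethylsilyloxy)-13,14,15,16-tetranorlabd-8(17)-en-12-oate
Conditions: Ph3PCH3Br, KOtBu, toluene, 80 °C
Reagents that add atoms: methyltriphenylphosphonium bromide, C[P+](c1ccccc1)(c1ccccc1)c1ccccc1.[Br-]
Why: Wittig methylenation: the unstabilised ylide converts the hindered C8 ketone into the C8=C17 alkene, the tert-butyl ester is not attacked, and C9 is already in the configuration that the basic medium favours.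

Step 14
Reactants: 23 tert-butyl (2R,5R,9R,10R)-2-(tert-butyldimethylsilyloxy)-13,14,15,16-tetranorlabd-8(17)-en-12-oate
Product: 24 (2R,5R,9R,10R)-2-(tert-butyldimethylsilyloxy)-13,14,15,16-tetranorlabd-8(17)-en-12-ol
Conditions: LiAlH4, THF, 0 → 23 °C
Reagents that add atoms: none
Why: Hydride reduction of the ester to the primary C12 alcohol; the isolated alkene and the silyl ether are inert to LiAlH4.

Step 15
Reactants: 24 (2R,5R,9R,10R)-2-(tert-butyldimethylsilyloxy)-13,14,15,16-tetranorlabd-8(17)-en-12-ol
Product: 25 (2R,5R,9R,10R)-2-(tert-butyldimethylsilyloxy)-12-iodo-13,14,15,16-tetranorlabd-8(17)-ene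
Conditions: I2, PPh3, imidazole, CH2Cl2, 0 → 23 °C
Reagents that add atoms: iodine, [I][I]
Why: Appel-type iodination: the alkoxyphosphonium ion is displaced by iodide in an SN2 reaction at the unhindered primary C12.

Step 16
Reactants: 26 methyl 4-hydroxybut-2-ynoate
Product: 27 methyl (Z)-4-hydroxy-3-iodobut-2-enoate
Conditions: NaI, AcOH, 70 °C
Reagents that add atoms: sodium iodide, [Na+].[I-]
Why: Hydroiodination of an ynoate: iodide adds in conjugate fashion to C3 and the allenolate is protonated anti, giving the (Z)-β-iodo enoate with iodine cis to the ester and the hydroxymethyl group trans, so that no butenolide can form.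

Step 17
Reactants: 27 methyl (Z)-4-hydroxy-3-iodobut-2-enoate
Product: 28 methyl (Z)-4-(tert-butyldimethylsilyloxy)-3-iodobut-2-enoate
Conditions: TBSCl, imidazole, CH2Cl2, 0 → 23 °C
Reagents that add atoms: tert-butyldimethylsilyl chloride, CC(C)(C)[Si](C)(C)Cl
Why: Silylation of the primary alcohol removes the acidic proton that would quench the organozinc partner.

Step 18
Reactants: 25 (2R,5R,9R,10R)-2-(tert-butyldimethylsilyloxy)-12-iodo-13,14,15,16-tetranorlabd-8(17)-ene; 28 methyl (Z)-4-(tert-butyldimethylsilyloxy)-3-iodobut-2-enoate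
Product: 30 methyl (2R,5R,9R,10R,13E)-2,16-bis(tert-butyldimethylsilyloxy)labda-8(17),13-dien-15-oate, via alkylzinc iodide 29 (not isolated)
Conditions: Zn dust (activated with BrCH2CH2Br and Me3SiCl), DMA/THF, 40 °C; then 28, PdCl2(dppf)·CH2Cl2 (5 mol %), THF, 23 → 45 °C
Reagents that add atoms: none
Why: Negishi coupling: zinc inserts into the primary C–I bond and the alkylzinc iodide couples with the vinyl iodide under palladium catalysis (oxidative addition, transmetalation, reductive elimination) with retention of alkene geometry, so C12 ends cis to the ester, which is the 13E configuration of the target; ester, silyl ethers and the exocyclic alkene tolerate the organozinc.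

Step 19
Reactants: 30 methyl (2R,5R,9R,10R,13E)-2,16-bis(tert-butyldimethylsilyloxy)labda-8(17),13-dien-15-oate
Product: 32 (2R,5R,9R,10R,13E)-2,16-dihydroxylabda-8(17),13-dien-15-oic acid, via diol methyl ester 31 (not isolated)
Conditions: Bu4NF (4 equiv), THF, 23 → 45 °C; then LiOH, MeOH/H2O, 23 °C; 1 M HCl to pH 3
Reagents that add atoms: lithium hydroxide, [Li+].[OH-]
Why: Fluoride-mediated desilylation of both silyl ethers followed by saponification of the conjugated methyl ester (addition–elimination at the acyl carbon); the C16 hydroxyl is trans to the carboxyl group and cannot lactonise.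

Step 20
Reactants: 32 (2R,5R,9R,10R,13E)-2,16-dihydroxylabda-8(17),13-dien-15-oic acid
Product: 33 (2R,5R,9R,10R,13E)-16-acetoxy-2-hydroxylabda-8(17),13-dien-15-oic acid
Conditions: AcCl (1.2 equiv), 2,4,6-collidine, CH2Cl2, −78 → −40 °C; aqueous work-up
Reagents that add atoms: acetyl chloride, CC(=O)Cl
Why: Chemoselective O-acetylation: at low temperature with a hindered pyridine base, acetyl chloride acylates the unhindered primary allylic C16 hydroxyl much faster than the secondary C2 hydroxyl, and any mixed anhydride formed at the carboxyl group is hydrolysed on aqueous work-up.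

**Compound list**

1 | dimedone (5,5-dimethylcyclohexane-1,3-dione) | CC1(C)CC(=O)CC(=O)C1 | starting material
2 | 3-isobutoxy-5,5-dimethylcyclohex-2-en-1-one | CC(C)COC1=CC(=O)CC(C)(C)C1 | intermediate
3 | allyl chloroformate | C=CCOC(=O)Cl | starting material
4 | lithium 5-isobutoxy-3,3-dimethylcyclohexa-1,5-dien-1-olate (α′-enolate of 2) | [Li]OC1=CC(C)(C)CC(OCC(C)C)=C1 | intermediate (not isolated)
5 | allyl 5-isobutoxy-3,3-dimethylcyclohexa-1,5-dien-1-yl carbonate | C=CCOC(=O)OC1=CC(C)(C)CC(OCC(C)C)=C1 | intermediate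
6 | (R)-6-allyl-3-isobutoxy-5,5-dimethylcyclohex-2-en-1-one | C=CC[C@H]1C(=O)C=C(OCC(C)C)CC1(C)C | intermediate
7 | lithium (6R)-6-allyl-3-isobutoxy-5,5-dimethyl-1-[(trimethylsilyl)methyl]cyclohex-2-en-1-olate (either carbinol epimer) | C=CC[C@H]1C(O[Li])(C[Si](C)(C)C)C=C(OCC(C)C)CC1(C)C | intermediate (not isolated)
8 | (R)-4-allyl-5,5-dimethyl-3-[(trimethylsilyl)methyl]cyclohex-2-en-1-one | C=CC[C@H]1C(C[Si](C)(C)C)=CC(=O)CC1(C)C | intermediate
9 | (1R,4R)-4-allyl-5,5-dimethyl-3-[(trimethylsilyl)methyl]cyclohex-2-en-1-ol (hydroxyl trans to allyl) | C=CC[C@H]1C(C[Si](C)(C)C)=C[C@H](O)CC1(C)C | intermediate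
10 | tert-butyl{[(1R,4R)-4-allyl-5,5-dimethyl-3-[(trimethylsilyl)methyl]cyclohex-2-en-1-yl]oxy}dimethylsilane | C=CC[C@H]1C(C[Si](C)(C)C)=C[C@H](O[Si](C)(C)C(C)(C)C)CC1(C)C | intermediate
11 | tert-butyl{[(1R,4R)-4-allyl-3,3-dimethyl-5-methylidenecyclohexyl]oxy}dimethylsilane (ring A with exocyclic C10=C20) | C=CC[C@H]1C(=C)C[C@H](O[Si](C)(C)C(C)(C)C)CC1(C)C | intermediate
12 | bis(3-methylbutan-2-yl){3-[(1R,4R)-4-(tert-butyldimethylsilyloxy)-2,2-dimethyl-6-methylidenecyclohexyl]propyl}borane | CC(C)C(C)B(CCC[C@H]1C(=C)C[C@H](O[Si](C)(C)C(C)(C)C)CC1(C)C)C(C)C(C)C | intermediate (not isolated)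
13 | 3-[(1R,4R)-4-(tert-butyldimethylsilyloxy)-2,2-dimethyl-6-methylidenecyclohexyl]propan-1-ol | OCCC[C@H]1C(=C)C[C@H](O[Si](C)(C)C(C)(C)C)CC1(C)C | intermediate
14 | 3-[(1R,4R)-4-(tert-butyldimethylsilyloxy)-2,2-dimethyl-6-methylidenecyclohexyl]propanal | O=CCC[C@H]1C(=C)C[C@H](O[Si](C)(C)C(C)(C)C)CC1(C)C | intermediate (not isolated)
15 | 3-[(1R,4R)-4-(tert-butyldimethylsilyloxy)-2,2-dimethyl-6-methylidenecyclohexyl]propanoic acid | OC(=O)CC[C@H]1C(=C)C[C@H](O[Si](C)(C)C(C)(C)C)CC1(C)C | intermediate
16 | mixed anhydride of 15 with isobutyl hydrogen carbonate | CC(C)COC(=O)OC(=O)CC[C@H]1C(=C)C[C@H](O[Si](C)(C)C(C)(C)C)CC1(C)C | intermediate (not isolated)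
17 | 1-diazo-4-[(1R,4R)-4-(tert-butyldimethylsilyloxy)-2,2-dimethyl-6-methylidenecyclohexyl]butan-2-one (ring A diazoketone) | [N-]=[N+]=CC(=O)CC[C@H]1C(=C)C[C@H](O[Si](C)(C)C(C)(C)C)CC1(C)C | intermediate
18 | (2R,5R,9S,10R)-2-(tert-butyldimethylsilyloxy)-9,20-cyclo-11,12,13,14,15,16,17-heptanorlabdan-8-one (ring B cyclohexanone fused to ring A at C5–C10; cyclopropane C9–C10–C20; C20 anti to H5) | O=C1CC[C@@H]2C(C)(C)C[C@@H](O[Si](C)(C)C(C)(C)C)C[C@]23C[C@H]13 | intermediate
19 | tert-butyl bromoacetate | CC(C)(C)OC(=O)CBr | starting material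
20 | lithium (2R,5R,10R)-2-(tert-butyldimethylsilyloxy)-11,12,13,14,15,16,17-heptanorlabd-8-en-8-olate (C8–C9 enolate, C10 methyl) | [Li]OC1CC[C@@H]2C(C)(C)C[C@@H](O[Si](C)(C)C(C)(C)C)C[C@@]2(C)C=1 | intermediate (not isolated)
21 | tert-butyl (2R,5R,9R,10R)-2-(tert-butyldimethylsilyloxy)-8-oxo-13,14,15,16,17-pentanorlabdan-12-oate (C9 epimer, side chain axial) | O=C1CC[C@@H]2C(C)(C)C[C@@H](O[Si](C)(C)C(C)(C)C)C[C@@]2(C)[C@H]1CC(=O)OC(C)(C)C | intermediate (not isolated)
22 | tert-butyl (2R,5R,9S,10R)-2-(tert-butyldimethylsilyloxy)-8-oxo-13,14,15,16,17-pentanorlabdan-12-oate (side chain equatorial) | O=C1CC[C@@H]2C(C)(C)C[C@@H](O[Si](C)(C)C(C)(C)C)C[C@@]2(C)[C@@H]1CC(=O)OC(C)(C)C | intermediate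
23 | tert-butyl (2R,5R,9R,10R)-2-(tert-butyldimethylsilyloxy)-13,14,15,16-tetranorlabd-8(17)-en-12-oate | C=C1CC[C@@H]2C(C)(C)C[C@@H](O[Si](C)(C)C(C)(C)C)C[C@@]2(C)[C@@H]1CC(=O)OC(C)(C)C | intermediate
24 | (2R,5R,9R,10R)-2-(tert-butyldimethylsilyloxy)-13,14,15,16-tetranorlabd-8(17)-en-12-ol | C=C1CC[C@@H]2C(C)(C)C[C@@H](O[Si](C)(C)C(C)(C)C)C[C@@]2(C)[C@@H]1CCO | intermediate
25 | (2R,5R,9R,10R)-2-(tert-butyldimethylsilyloxy)-12-iodo-13,14,15,16-tetranorlabd-8(17)-ene | C=C1CC[C@@H]2C(C)(C)C[C@@H](O[Si](C)(C)C(C)(C)C)C[C@@]2(C)[C@@H]1CCI | intermediate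
26 | methyl 4-hydroxybut-2-ynoate | COC(=O)C#CCO | starting material
27 | methyl (Z)-4-hydroxy-3-iodobut-2-enoate | COC(=O)/C=C(\I)CO | intermediate
28 | methyl (Z)-4-(tert-butyldimethylsilyloxy)-3-iodobut-2-enoate | COC(=O)/C=C(\I)CO[Si](C)(C)C(C)(C)C | intermediate
29 | [(2R,5R,9R,10R)-2-(tert-butyldimethylsilyloxy)-13,14,15,16-tetranorlabd-8(17)-en-12-yl]zinc iodide | C=C1CC[C@@H]2C(C)(C)C[C@@H](O[Si](C)(C)C(C)(C)C)C[C@@]2(C)[C@@H]1CC[Zn]I | intermediate (not isolated)
30 | methyl (2R,5R,9R,10R,13E)-2,16-bis(tert-butyldimethylsilyloxy)labda-8(17),13-dien-15-oate | C=C1CC[C@@H]2C(C)(C)C[C@@H](O[Si](C)(C)C(C)(C)C)C[C@@]2(C)[C@@H]1CC/C(=C\C(=O)OC)CO[Si](C)(C)C(C)(C)C | intermediate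
31 | methyl (2R,5R,9R,10R,13E)-2,16-dihydroxylabda-8(17),13-dien-15-oate | C=C1CC[C@@H]2C(C)(C)C[C@@H](O)C[C@@]2(C)[C@@H]1CC/C(=C\C(=O)OC)CO | intermediate (not isolated)
32 | (2R,5R,9R,10R,13E)-2,16-dihydroxylabda-8(17),13-dien-15-oic acid | C=C1CC[C@@H]2C(C)(C)C[C@@H](O)C[C@@]2(C)[C@@H]1CC/C(=C\C(=O)O)CO | intermediate
33 | (2R,5R,9R,10R,13E)-16-acetoxy-2-hydroxylabda-8(17),13-dien-15-oic acid (CNP0292310.2) | C=C1CC[C@@H]2C(C)(C)C[C@@H](O)C[C@@]2(C)[C@@H]1CC/C(=C\C(=O)O)COC(C)=O | target

**Count and risks**

Total steps: 20. Longest linear sequence: 18 (steps 1–15 and 18–20); steps 16–17 prepare the iodoenoate 28.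

Steps most likely to fail:

1. Step 11. The carbenoid may insert into the tertiary allylic C5–H bond, dimerise, or attack the axial face of the alkene and give the cis-fused isomer. Fallback (sets out from 13, returns at 22): alcohol 13 is oxidised only as far as aldehyde 14 (TEMPO, PhI(OAc)2, CH2Cl2, no water), which is isolated. Homologation with methyl diazoacetate and SnCl2 (Roskamp reaction) gives the β-keto ester methyl 5-[(1R,4R)-4-(tert-butyldimethylsilyloxy)-2,2-dimethyl-6-methylidenecyclohexyl]-3-oxopentanoate F5. SnCl4 in CH2Cl2 then protonates the C10=C20 alkene, and the tin-bound enol captures the tertiary C10 cation through C9 on the same equatorial side (cation–olefin cyclisation of an unsaturated β-keto ester), giving the trans-fused bicyclic β-keto ester F6 with C20 already a methyl group. C-alkylation with 19 (K2CO3, DMF) gives the C9-quaternary diester F7. Krapcho demethoxycarbonylation (LiCl, wet DMSO, heat) and the NaOMe equilibration of step 12 return keto ester 22.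

2. Step 12. Proton exchange between the enolate and the alkylated ketone may lead to polyalkylation or C7 alkylation, and C-alkylation at the neopentyl-type C9 may be slow enough for O-alkylation to compete. Fallback (sets out from 18, returns at 22): after the Li/NH3 cleavage, enolate 20 is trapped on oxygen with allyl chloroformate 3 as the allyl enol carbonate F8. Pd(PPh3)4 (zerovalent palladium) in THF brings about decarboxylative allylation at C9 under neutral conditions (Tsuji allylation), and NaOMe equilibration gives the 9-allyl ketone with equatorial side chain F9. OsO4/NaIO4 cleavage of the allyl group gives the keto aldehyde F10, Pinnick oxidation gives the keto acid F11, and esterification with tert-butyl 2,2,2-trichloroacetimidate returns 22.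

3. Step 3. Enantioselection at a tertiary centre next to the gem-dimethyl carbon may be insufficient, and proton transfer between enolate and product may cause double allylation. Fallback (sets out from 2, returns at 9): compound 2 is deprotonated as in step 2 (dienolate 4) and alkylated with allyl bromide to racemic 6-allyl-3-isobutoxy-5,5-dimethylcyclohex-2-en-1-one F1. The conditions of step 4 give, through the racemic lithium carbinolate F2, the racemic enone F3. The reagent-controlled reduction of step 5 then serves as a divergent resolution: the (R)-enone gives 9, while the (S)-enone gives the cis-configured (1R,4S)-alcohol F4, which is removed by chromatography. The route continues from 9.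

**Further compounds**

F1 | step 3 | racemic 6-allyl-3-isobutoxy-5,5-dimethylcyclohex-2-en-1-one | C=CCC1C(=O)C=C(OCC(C)C)CC1(C)C
F2 | step 3 | racemic lithium 6-allyl-3-isobutoxy-5,5-dimethyl-1-[(trimethylsilyl)methyl]cyclohex-2-en-1-olate | C=CCC1C(O[Li])(C[Si](C)(C)C)C=C(OCC(C)C)CC1(C)C
F3 | step 3 | racemic 4-allyl-5,5-dimethyl-3-[(trimethylsilyl)methyl]cyclohex-2-en-1-one | C=CCC1C(C[Si](C)(C)C)=CC(=O)CC1(C)C
F4 | step 3 | (1R,4S)-4-allyl-5,5-dimethyl-3-[(trimethylsilyl)methyl]cyclohex-2-en-1-ol (hydroxyl cis to allyl) | C=CC[C@@H]1C(C[Si](C)(C)C)=C[C@H](O)CC1(C)C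
F5 | step 11 | methyl 5-[(1R,4R)-4-(tert-butyldimethylsilyloxy)-2,2-dimethyl-6-methylidenecyclohexyl]-3-oxopentanoate | COC(=O)CC(=O)CC[C@H]1C(=C)C[C@H](O[Si](C)(C)C(C)(C)C)CC1(C)C
F6 | step 11 | methyl (2R,5R,10R)-2-(tert-butyldimethylsilyloxy)-8-oxo-12,13,14,15,16,17-hexanorlabdan-11-oate (trans-fused β-keto ester, C9 enolisable) | O=C1CC[C@@H]2C(C)(C)C[C@@H](O[Si](C)(C)C(C)(C)C)C[C@@]2(C)C1C(=O)OC
F7 | step 11 | C9-alkylated diester of F6 (C9 bears CO2Me and CH2CO2tBu; C9 configuration open) | O=C1CC[C@@H]2C(C)(C)C[C@@H](O[Si](C)(C)C(C)(C)C)C[C@@]2(C)C1(CC(=O)OC(C)(C)C)C(=O)OC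
F8 | step 12 | allyl enol carbonate of enolate 20 (C8–O carbonate, C8=C9) | C=CCOC(=O)OC1CC[C@@H]2C(C)(C)C[C@@H](O[Si](C)(C)C(C)(C)C)C[C@@]2(C)C=1
F9 | step 12 | (2R,5R,9S,10R)-9-allyl-8-ketone (allyl in place of the acetate side chain of 22, equatorial) | O=C1CC[C@@H]2C(C)(C)C[C@@H](O[Si](C)(C)C(C)(C)C)C[C@@]2(C)[C@@H]1CC=C
F10 | step 12 | (2R,5R,9S,10R)-2-(tert-butyldimethylsilyloxy)-8-oxo-13,14,15,16,17-pentanorlabdan-12-al | O=C1CC[C@@H]2C(C)(C)C[C@@H](O[Si](C)(C)C(C)(C)C)C[C@@]2(C)[C@@H]1CC=O
F11 | step 12 | (2R,5R,9S,10R)-2-(tert-butyldimethylsilyloxy)-8-oxo-13,14,15,16,17-pentanorlabdan-12-oic acid | O=C1CC[C@@H]2C(C)(C)C[C@@H](O[Si](C)(C)C(C)(C)C)C[C@@]2(C)[C@@H]1CC(=O)O
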